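**Plan**
The chain is numbered C1 (alkene CH on the guaiacyl ring) to C7 (carbinol carbon on the 4-hydroxyphenyl ring).
Retrosynthesis: the enolised C3/C5 diketone is traced back to a 3,5-disubstituted isoxazole (N on C3, O on C5); then the C7–H bond is cut (aryl ketone), then C6–C7 (acylation of the isoxazole 5-methyl anion), then C1=C2 (Horner–Wadsworth–Emmons).
Forward: no ring is built, since the isoxazole ring is bought; C1=C2 is joined first, C6–C7 second, C7 is reduced, and the ring is opened last by N–O cleavage and hydrolysis.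
Enabling feature: C7 is a benzylic carbinol β to the C5 carbonyl of the C3/C5 1,3-diketone; while C3, C4 and C5 sit in the aromatic isoxazole ring, C7 is the only carbonyl and a plain aryl ketone.
Stereochemistry: C7 (S) comes from an enzymatic ketone reduction (hydride to the Re face); the E alkene comes from the olefination.

Key step: step 7

Remark: the target is a β-diketone drawn as its C3 enol; diketone and enol forms, and with them the C3=C4 enol geometry, interconvert by proton transfer, so the route delivers this equilibrating compound, written below in the drawn form.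

**Route**

Step 1
Reactants: 1 vanillin (4-hydroxy-3-methoxybenzaldehyde)
Product: 2 4-[(tert-butyldimethylsilyl)oxy]-3-methoxybenzaldehyde
Conditions: TBSCl, imidazole, DMF, 0 °C → rt
Reagents that add atoms: tert-butyldimethylsilyl chloride, CC(C)(C)[Si](C)(C)Cl
Why: Imidazole-promoted silyl ether formation should be clean because the phenol is the only nucleophilic group, and it removes the acidic proton that would otherwise quench the phosphonate anion of step 3.

Step 2
Reactants: 3 3-(chloromethyl)-5-methylisoxazole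
Product: 4 diethyl [(5-methylisoxazol-3-yl)methyl]phosphonate
Conditions: P(OEt)3 (neat, excess), 150 °C, EtCl distilled off
Reagents that add atoms: triethyl phosphite, CCOP(OCC)OCC
Why: In this Michaelis–Arbuzov reaction the activated heteroarylmethyl chloride should be displaced by the phosphite and the resulting phosphonium salt dealkylated by chloride.

Step 3
Reactants: 4 diethyl [(5-methylisoxazol-3-yl)methyl]phosphonate; 2 4-[(tert-butyldimethylsilyl)oxy]-3-methoxybenzaldehyde
Product: 5 3-[(E)-2-{4-[(tert-butyldimethylsilyl)oxy]-3-methoxyphenyl}ethenyl]-5-methylisoxazole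
Conditions: NaH, THF, 0 °C → rt
Reagents that add atoms: none
Why: Horner–Wadsworth–Emmons olefination of a non-enolisable aryl aldehyde with a heteroarylmethyl phosphonate anion should give the conjugated E alkene, since the reversible addition funnels through the less crowded anti adduct before phosphate loss.

Step 4
Reactants: 6 methyl 4-hydroxybenzoate
Product: 7 methyl 4-[(tert-butyldimethylsilyl)oxy]benzoate
Conditions: TBSCl, imidazole, DMF, rt
Reagents that add atoms: tert-butyldimethylsilyl chloride, CC(C)(C)[Si](C)(C)Cl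
Why: Silyl ether formation at the single phenol should give an ester with no acidic proton, fit to meet a carbanion.

Step 5
Reactants: 5 3-[(E)-2-{4-[(tert-butyldimethylsilyl)oxy]-3-methoxyphenyl}ethenyl]-5-methylisoxazole; 7 methyl 4-[(tert-butyldimethylsilyl)oxy]benzoate
Product: 10 1-{4-[(tert-butyldimethylsilyl)oxy]phenyl}-2-{3-[(E)-2-{4-[(tert-butyldimethylsilyl)oxy]-3-methoxyphenyl}ethenyl]isoxazol-5-yl}ethan-1-one, via 5-(lithiomethyl)isoxazole 8 (not isolated), via lithium enolate 9 (not isolated)
Conditions: LiN(iPr)2 (LDA, 2.2 equiv), THF, −78 °C; then 7, −78 → −40 °C; AcOH quench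
Reagents that add atoms: none
Why: Lateral metalation of the 5-methyl group of a 3,5-disubstituted isoxazole followed by Claisen-type acylation with a non-enolisable aryl ester should form C6–C7, the second equivalent of amide base holding the acidic ketone as its enolate so that the lateral anion is not lost to proton transfer.

Step 6
Reactants: 10 1-{4-[(tert-butyldimethylsilyl)oxy]phenyl}-2-{3-[(E)-2-{4-[(tert-butyldimethylsilyl)oxy]-3-methoxyphenyl}ethenyl]isoxazol-5-yl}ethan-1-one
Product: 11 1-(4-hydroxyphenyl)-2-{3-[(E)-2-(4-hydroxy-3-methoxyphenyl)ethenyl]isoxazol-5-yl}ethan-1-one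
Conditions: Bu4NF, AcOH, THF, 0 °C
Reagents that add atoms: none
Why: Fluoride cleavage of the two aryl silyl ethers, buffered with acetic acid so that the acidic C6 methylene never sees a basic medium, should free both phenols and give a substrate soluble enough for an aqueous enzymatic step.

Step 7
Reactants: 11 1-(4-hydroxyphenyl)-2-{3-[(E)-2-(4-hydroxy-3-methoxyphenyl)ethenyl]isoxazol-5-yl}ethan-1-one
Product: 12 (S)-1-(4-hydroxyphenyl)-2-{3-[(E)-2-(4-hydroxy-3-methoxyphenyl)ethenyl]isoxazol-5-yl}ethan-1-ol
Conditions: (S)-selective ketoreductase (picked from a panel screen), NADP+ (cat.), glucose dehydrogenase, D-glucose, KH2PO4/K2HPO4 buffer pH 7.0, DMSO (10% v/v), 30 °C, dark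
Reagents that add atoms: none
Why: The ketoreductase holds NADPH and the ketone so that the dihydronicotinamide hydride is passed to the Re face of the C7 carbonyl while an active-site tyrosine protonates the oxygen; glucose dehydrogenase with D-glucose regenerates NADPH and makes the reduction effectively irreversible, which helps with an aryl ketone stabilised by a para-hydroxyl. The closest known reaction type is the biocatalytic asymmetric reduction of prochiral aryl alkyl ketones with cofactor recycling. No ring is formed and no skeletal bond is made; only the C7–H bond is new. The C7 stereocentre is controlled by the enzyme pocket alone, so a panel holding enzymes of both facial preferences is screened and the member that gives the S carbinol is used. The step needs enantiofacial selectivity and chemoselectivity for C7; the substrate secures the latter because C3 and C5 are locked in the aromatic isoxazole ring, so C7 is the only carbonyl, and the unequal 4-hydroxyphenyl and CH2–isoxazolyl–styryl arms give the pocket two clearly different groups to tell apart. At pH 7 and 30 °C the free phenols and the E alkene should be left alone and the 4-hydroxybenzylic alcohol should not lose water.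

Step 8
Reactants: 12 (S)-1-(4-hydroxyphenyl)-2-{3-[(E)-2-(4-hydroxy-3-methoxyphenyl)ethenyl]isoxazol-5-yl}ethan-1-ol
Product: 13 (1E,3Z,7S)-3-amino-7-hydroxy-1-(4-hydroxy-3-methoxyphenyl)-7-(4-hydroxyphenyl)hepta-1,3-dien-5-one (chain numbered as in the plan)
Conditions: Mo(CO)6 (1 equiv), MeCN/H2O (10:1), 80 °C, N2
Reagents that add atoms: none
Why: Reductive N–O cleavage of an isoxazole by zerovalent molybdenum with water as proton source is an established route to chelated β-amino enones and, being neutral, should leave the C1=C2 alkene, the phenols and the C7 carbinol untouched.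

Step 9
Reactants: 13 (1E,3Z,7S)-3-amino-7-hydroxy-1-(4-hydroxy-3-methoxyphenyl)-7-(4-hydroxyphenyl)hepta-1,3-dien-5-one
Product: 14 (1E,7S)-7-hydroxy-1-(4-hydroxy-3-methoxyphenyl)-7-(4-hydroxyphenyl)hept-1-ene-3,5-dione, written as its C3 enol (the target)
Conditions: NaOAc/AcOH buffer (pH 4.5), THF/H2O, 25–40 °C
Reagents that add atoms: water, O
Why: Hydrolysis of the vinylogous amide (C4 protonation, water addition at C3, loss of ammonia) should release the enolised diketone at a pH too mild for dehydration or ionisation at C7, so the S configuration is carried through unchanged.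

**Compound list**
1 | vanillin (4-hydroxy-3-methoxybenzaldehyde) | COc1cc(C=O)ccc1O | starting material
2 | 4-[(tert-butyldimethylsilyl)oxy]-3-methoxybenzaldehyde | COc1cc(C=O)ccc1O[Si](C)(C)C(C)(C)C | intermediate
3 | 3-(chloromethyl)-5-methylisoxazole | Cc1cc(CCl)no1 | starting material
4 | diethyl [(5-methylisoxazol-3-yl)methyl]phosphonate | CCOP(=O)(Cc1cc(C)on1)OCC | intermediate
5 | 3-[(E)-2-{4-[(tert-butyldimethylsilyl)oxy]-3-methoxyphenyl}ethenyl]-5-methylisoxazole | COc1cc(/C=C/c2cc(C)on2)ccc1O[Si](C)(C)C(C)(C)C | intermediate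
6 | methyl 4-hydroxybenzoate | COC(=O)c1ccc(O)cc1 | starting material
7 | methyl 4-[(tert-butyldimethylsilyl)oxy]benzoate | COC(=O)c1ccc(O[Si](C)(C)C(C)(C)C)cc1 | intermediate
8 | 3-[(E)-2-{4-[(tert-butyldimethylsilyl)oxy]-3-methoxyphenyl}ethenyl]-5-(lithiomethyl)isoxazole | COc1cc(/C=C/c2cc(C[Li])on2)ccc1O[Si](C)(C)C(C)(C)C | intermediate
9 | lithium (Z)-enolate of ketone 10 | COc1cc(/C=C/c2cc(/C=C(\[O-])c3ccc(O[Si](C)(C)C(C)(C)C)cc3)on2)ccc1O[Si](C)(C)C(C)(C)C.[Li+] | intermediate
10 | 1-{4-[(tert-butyldimethylsilyl)oxy]phenyl}-2-{3-[(E)-2-{4-[(tert-butyldimethylsilyl)oxy]-3-methoxyphenyl}ethenyl]isoxazol-5-yl}ethan-1-one | COc1cc(/C=C/c2cc(CC(=O)c3ccc(O[Si](C)(C)C(C)(C)C)cc3)on2)ccc1O[Si](C)(C)C(C)(C)C | intermediate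
11 | 1-(4-hydroxyphenyl)-2-{3-[(E)-2-(4-hydroxy-3-methoxyphenyl)ethenyl]isoxazol-5-yl}ethan-1-one | COc1cc(/C=C/c2cc(CC(=O)c3ccc(O)cc3)on2)ccc1O | intermediate
12 | (S)-1-(4-hydroxyphenyl)-2-{3-[(E)-2-(4-hydroxy-3-methoxyphenyl)ethenyl]isoxazol-5-yl}ethan-1-ol | COc1cc(/C=C/c2cc(C[C@H](O)c3ccc(O)cc3)on2)ccc1O | intermediate
13 | (1E,3Z,7S)-3-amino-7-hydroxy-1-(4-hydroxy-3-methoxyphenyl)-7-(4-hydroxyphenyl)hepta-1,3-dien-5-one | COc1cc(/C=C/C(N)=C/C(=O)C[C@H](O)c2ccc(O)cc2)ccc1O | intermediate
14 | (1E,7S)-7-hydroxy-1-(4-hydroxy-3-methoxyphenyl)-7-(4-hydroxyphenyl)hept-1-ene-3,5-dione, C3 enol form | COc1cc(/C=C/C(O)=C\C(=O)C[C@H](O)c2ccc(O)cc2)ccc1O | target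

**Count and risks**
Total step count: 9. Longest linear sequence: 7 steps (steps 1, 3, 5, 6, 7, 8, 9).

Steps most likely to fail:

1. Step 7. The enzyme may turn over slowly or with poor facial selectivity, because the carbonyl is flanked by two large groups, is deactivated by the para-hydroxyl and belongs to a substrate that dissolves poorly in buffer. The fallback sets out from 10: asymmetric transfer hydrogenation with RuCl[(S,S)-TsDPEN](p-cymene), a divalent ruthenium catalyst, in HCO2H/Et3N (5:2) at 30 °C should deliver hydride to the same face. This should give (S)-1-{4-[(tert-butyldimethylsilyl)oxy]phenyl}-2-{3-[(E)-2-{4-[(tert-butyldimethylsilyl)oxy]-3-methoxyphenyl}ethenyl]isoxazol-5-yl}ethan-1-ol F1. Desilylation with Bu4NF/AcOH in THF at 0 °C then comes back to the route at 12.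

2. Step 8. At 80 °C the 4-hydroxybenzylic carbinol may ionise through a para-quinone methide, causing loss of water across C6–C7 or erosion of the C7 configuration, and binding of the free phenols to molybdenum may slow the N–O cleavage. The fallback sets out from 12: silylation of all three hydroxyls with excess TBSCl and imidazole in DMF at 40 °C should give 3-[(E)-2-{4-[(tert-butyldimethylsilyl)oxy]-3-methoxyphenyl}ethenyl]-5-[(2S)-2-[(tert-butyldimethylsilyl)oxy]-2-{4-[(tert-butyldimethylsilyl)oxy]phenyl}ethyl]isoxazole F2, which can no longer form a quinone methide. Mo(CO)6 in MeCN/H2O at 80 °C should then open the ring to (1E,3Z,7S)-3-amino-7-[(tert-butyldimethylsilyl)oxy]-1-{4-[(tert-butyldimethylsilyl)oxy]-3-methoxyphenyl}-7-{4-[(tert-butyldimethylsilyl)oxy]phenyl}hepta-1,3-dien-5-one F3. Bu4NF/AcOH in THF at 0 °C removes the three silyl groups and comes back to the route at 13.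

3. Step 5. The acylation may stall through proton transfer from the acidic ketone to the lateral anion, or the anion may add a second time to the ketone. The fallback sets out from 5: the lateral anion 8 (LiN(iPr)2, THF, −78 °C) is added to 4-[(tert-butyldimethylsilyl)oxy]benzaldehyde, which gives a non-acidic alkoxide and cannot over-add. Work-up should give rac-1-{4-[(tert-butyldimethylsilyl)oxy]phenyl}-2-{3-[(E)-2-{4-[(tert-butyldimethylsilyl)oxy]-3-methoxyphenyl}ethenyl]isoxazol-5-yl}ethan-1-ol F4. Oxidation with Dess–Martin periodinane and NaHCO3 in CH2Cl2 comes back to the route at 10.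

**Further compounds**
F1 | step 7 | (S)-1-{4-[(tert-butyldimethylsilyl)oxy]phenyl}-2-{3-[(E)-2-{4-[(tert-butyldimethylsilyl)oxy]-3-methoxyphenyl}ethenyl]isoxazol-5-yl}ethan-1-ol | COc1cc(/C=C/c2cc(C[C@H](O)c3ccc(O[Si](C)(C)C(C)(C)C)cc3)on2)ccc1O[Si](C)(C)C(C)(C)C
F2 | step 8 | 3-[(E)-2-{4-[(tert-butyldimethylsilyl)oxy]-3-methoxyphenyl}ethenyl]-5-[(2S)-2-[(tert-butyldimethylsilyl)oxy]-2-{4-[(tert-butyldimethylsilyl)oxy]phenyl}ethyl]isoxazole | COc1cc(/C=C/c2cc(C[C@H](O[Si](C)(C)C(C)(C)C)c3ccc(O[Si](C)(C)C(C)(C)C)cc3)on2)ccc1O[Si](C)(C)C(C)(C)C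
F3 | step 8 | (1E,3Z,7S)-3-amino-7-[(tert-butyldimethylsilyl)oxy]-1-{4-[(tert-butyldimethylsilyl)oxy]-3-methoxyphenyl}-7-{4-[(tert-butyldimethylsilyl)oxy]phenyl}hepta-1,3-dien-5-one | COc1cc(/C=C/C(N)=C/C(=O)C[C@H](O[Si](C)(C)C(C)(C)C)c2ccc(O[Si](C)(C)C(C)(C)C)cc2)ccc1O[Si](C)(C)C(C)(C)C
F4 | step 5 | rac-1-{4-[(tert-butyldimethylsilyl)oxy]phenyl}-2-{3-[(E)-2-{4-[(tert-butyldimethylsilyl)oxy]-3-methoxyphenyl}ethenyl]isoxazol-5-yl}ethan-1-ol | COc1cc(/C=C/c2cc(CC(O)c3ccc(O[Si](C)(C)C(C)(C)C)cc3)on2)ccc1O[Si](C)(C)C(C)(C)C
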